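Its constants are made up; what happens was integrated by code.

Ask what stands in this flask late in the run, once its L has reacted.

    L + L.X → L.L.X (k1 = 43 M⁻¹ s⁻¹)
    L + X → L.X (k2 = 0.14 M⁻¹ s⁻¹)
    G ⇌ Z (K3 = 0.38, k3 = 0.28 s⁻¹)
    L.X → G (k4 = 7.9 s⁻¹)

L 0.92 M; X 1.30 equiv; time 1.5 h

* how much G there is at 1.5 h, in percent of the L charged
* how much L.L.X there is at 1.5 h, in percent of the L charged
* how much Z there is at 1.5 h, in percent of the L charged

- percent here means L units held: one L.L.X counts as two
- run time (flask): 1.5 h

Reckon the crossover concentration first, 0.184 M: the level of L at which capture of L.X by L runs as fast as closure of L.X to G. Now two numbers clash. This flask starts at 5.01 times the crossover, so closure takes just 9.08% of the L used at the start. But capture fades as L falls, and below the crossover closure leads. Neither end gives the flask's share.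

So add it up. Closure clears L.X at 7.9 s⁻¹, far faster than X takes up L, at 0.167 s⁻¹. Treat L.X as a short-lived intermediate in quasi-steady state: each one made is used at once. Uptake is then the rate-limiting step, and its constant drops out of the split. Each L.X costs one L and each capture one more. At level L, closure therefore takes c/(c + 2L) of the L used, with c the crossover. Sum this from the charge down to nothing. With L now the charge, the share going through closure is (c/2L) ln(1 + 2L/c), here 24.0%. G and Z relax with a half-life of 0.0114 min, much shorter than the run, so split that share between them with Z over G at 0.38. My reckoning gives G 17.4%, Z 6.61% and L.L.X 76.0%.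

The forecast gives G 17.4%, L.L.X 76% and Z 6.6%. It rests on “how L.X splits between ring closure”.

The flask gives G 17.4%, L.L.X 76.0% and Z 6.62%. Now charge the neighbour flask with 0.23 M of L, keeping the equivalents and the time. It starts at 1.25 times the crossover. The same sum gives a closure share of 50.1%, which divides into G 36.3% and Z 13.8%, with L.L.X at 49.9%. The neighbour flask gives G 36.3%, Z 13.8% and L.L.X 49.9%.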